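**Two neighbours.** Set the ochre run beside the blue run. They hold the same Cat, with Sub charges of 0.600 M and 1.80 M, yet by 1.3 min they have made 0.053 M and 0.075 M of Prd.

| flask | Sub | Cat | Prd | time |
|---|---|---|---|---|
| ochre | 0.600 M | 0.0480 M |  |  |
| red | 0.600 M | 0.0480 M | 0.300 M |  |
| green | 0.600 M | 0.0960 M |  |  |
| blue | 1.80 M | 0.0480 M |  |  |
| teal | 1.50 M | 0.0480 M |  | 7.3 min |

- ochre run (time / min: [Prd] / M): 0.42: 0.018; 1.3: 0.053; 2.4: 0.136; 3.8: 0.227; 5.5: 0.301; 7.3: 0.330
- red run (time / min: [Prd] / M): 0.42: 0.311; 1.3: 0.367; 2.4: 0.430; 3.8: 0.520; 5.5: 0.593; 7.3: 0.644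
- green run (time / min: [Prd] / M): 0.42: 0.022; 1.3: 0.116; 2.4: 0.241; 3.8: 0.357; 5.5: 0.425; 7.3: 0.430
- blue run (time / min: [Prd] / M): 0.42: 0.022; 1.3: 0.075; 2.4: 0.154; 3.8: 0.261; 5.5: 0.372; 7.3: 0.449

(each reading ± 0.006 M)

1. apparent order in [Sub] of the starting rate, round the charge of the ochre run (the rate where two percent of its Sub have turned into Prd) (one fixed amount of Prd, the same in the runs compared)
2. apparent order in [Cat] of the starting rate, round the charge of the ochre run (the rate where two percent of its Sub have turned into Prd)
3. Prd in the teal run at 7.3 min, as a share of the Sub charged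

- Overall: Sub -> Prd, with Cat as catalyst.
- Constant volume, constant temperature.
- The analysis sees a species whether free or bound.
- An order is taken over about fifteen percent of the charge, up and down.

**Ceiling rate.** Read a rough order in Sub from those two amounts: 0.316 over that wide step, a reading with its scatter, as in saturation kinetics. The green run, with twice the Cat, has made 0.116 M by 1.3 min, which reads as a rough order in Cat of 1.13. Now take the steepest stretch of the blue run, 0.0764 M min⁻¹, as the ceiling rate. The steepest stretch of the ochre run reads 0.0755 M min⁻¹, about the same.

**Two times.** At this Cat, compare two times. The charge time is the Sub charged over the ceiling rate, 23.6 min for the blue run. The last reading of the blue run over the ceiling rate gives 5.87 min, its working time: the minutes at the ceiling that would make the Prd found. Their ratio is the share of the charge made into Prd by the last reading, for the blue run a quarter. The ochre run has a working time of 4.32 min.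

**Teal.** The teal run has a charge time of 19.6 min. Interpolate its working time on the logarithm of the charge, between ochre and blue: 5.62 min. My share is therefore 28.7%. The forecast gives 28.5% (27% to 30%), with orders 0.4 in Sub and 1 in Cat, reasoning that "The runs show saturation in Sub".

**The result.** The teal run gives 29.4%, with orders 0.13 in Sub and 0.62 in Cat.

    X + Sub ⇌ Cat.Sub, settled at all times (6.910 L mol⁻¹)
    Cat.Sub → Prd + X (2.340 min⁻¹)
    2 Sub → J (0.2502 L mol⁻¹ min⁻¹)
    Cat → X (1.332 min⁻¹)

By 2 Sub → J alone, the Sub of the teal run has a first half-life of 1.33 min. The result of the teal run means a working time of 5.77 min, between the 4.32 min of ochre and the 5.87 min of blue. The red run, counting the Prd it made, has a working time of 4.50 min, against 4.32 min for ochre.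

The runs are calculated from invented constants; noise was put on by code.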